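**Strategy**

1. Cuts: ring C is opened at O1–C2 to an ortho-hydroxyaryl ynone. This is cut at C4–C4a and O1–C8a into 3,4-dimethoxybenzyne and 3-(2,3,5,6-tetramethoxyphenyl)propiolic acid. The acid is cut at C3–C4 (CO2), C2–C3 (the CBr4 carbon) and C1'–C2 (a formyl carbon) back to 1,2,4,5-tetramethoxybenzene.
2. Enabling feature: on ring A the acyl carbon C4 (on C4a) and the ring oxygen O1 (on C8a) are ortho neighbours, and the 5-methoxy group lies next to C4a. Oxygen addition to a 3-alkoxyaryne followed by an acyl shift produces exactly this pattern, and the alkyne keeps the crowded C1' of the di-ortho-methoxylated ring B away from the bond-forming sites.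
3. Forward order: rings A and B are bought intact. Ring A becomes an ortho-silylaryl triflate, ring B gains a three-carbon alkynoic acid chain, the halves are joined by aryne insertion into the acid C–O bond, and ring C closes last, in the same flask, by O1–C2 bond formation.
4. Stereochemistry: none to set. The target has no stereocentre and no configured double bond, and the symmetry of ring B about its C1'–C4' axis rules out atropisomers.

Key step: step 7

Remark: the ortho-acyl phenoxide formed in the key step is expected to cyclise in the flask in which it forms, so the insertion and the closure of ring C are written as one step.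

**Route**

Step 1
Reactants: 1 3,4-dimethoxyphenol
Product: 2 3,4-dimethoxyphenyl N-isopropylcarbamate
Conditions: i-PrNCO, Et3N (cat.), CH2Cl2, rt
Reagents that add atoms: isopropyl isocyanate, CC(C)N=C=O
Why: Base-catalysed addition of the phenol O–H to the isocyanate (carbamoylation) is a clean way to install an ortho-directing group that can later be removed without hydrolysis.

Step 2
Reactants: 2 3,4-dimethoxyphenyl N-isopropylcarbamate
Product: 6 3,4-dimethoxy-2-(trimethylsilyl)phenyl N-isopropylcarbamate, via N-silyl carbamate 3 (not isolated), via 2-lithio N-silyl carbamate 4 (not isolated), via N-silyl 2-trimethylsilyl carbamate 5 (not isolated)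
Conditions: TBSOTf, TMEDA, Et2O, 0 °C to rt; n-BuLi (2.2 equiv, one of them neutralises TMEDA·HOTf), TMEDA, −78 °C; Me3SiCl, −78 °C to rt; aq. NaHSO4
Reagents that add atoms: chlorotrimethylsilane, C[Si](C)(C)Cl
Why: In situ N-silylation masks the acidic N–H so that the carbamate survives n-BuLi, directed ortho-metalation then takes place at C2, the only position flanked by both the carbamate oxygen and the 3-methoxy group, the aryllithium is trapped by Me3SiCl, and the labile N–Si bond is hydrolysed in the acidic work-up.

Step 3
Reactants: 6 3,4-dimethoxy-2-(trimethylsilyl)phenyl N-isopropylcarbamate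
Product: 8 3,4-dimethoxy-2-(trimethylsilyl)phenyl trifluoromethanesulfonate, via 3,4-dimethoxy-2-(trimethylsilyl)phenol 7 (not isolated)
Conditions: DBU, Et2NH, MeCN, 40 °C; then PhNTf2, rt
Reagents that add atoms: N-phenylbis(trifluoromethanesulfonimide), O=S(=O)(N(c1ccccc1)S(=O)(=O)C(F)(F)F)C(F)(F)F
Why: DBU deprotonates the N–H of the secondary carbamate and triggers an E1cB fragmentation to the phenoxide and isopropyl isocyanate (scavenged by Et2NH as a urea), and the phenoxide is then O-sulfonylated in the same flask by the mild triflyl donor PhNTf2 without touching the aryl C–Si bond.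

Step 4
Reactants: 9 1,2,4,5-tetramethoxybenzene
Product: 11 2,3,5,6-tetramethoxybenzaldehyde, via (2,3,5,6-tetramethoxyphenyl)lithium 10 (not isolated)
Conditions: n-BuLi, TMEDA, THF, 0 °C to rt; DMF, 0 °C; aq. HCl
Reagents that add atoms: N,N-dimethylformamide, CN(C)C=O
Why: Directed ortho-metalation at one of the two equivalent ring C–H positions, each lying between two methoxy groups, gives a doubly coordinated aryllithium that DMF formylates (Bouveault formylation).

Step 5
Reactants: 11 2,3,5,6-tetramethoxybenzaldehyde
Product: 12 3-(2,2-dibromovinyl)-1,2,4,5-tetramethoxybenzene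
Conditions: CBr4, PPh3, Zn dust, CH2Cl2, rt (ylide pre-formed); then 11, rt
Reagents that add atoms: carbon tetrabromide, BrC(Br)(Br)Br
Why: Corey–Fuchs dibromoolefination, a Wittig-type reaction of Ph3P=CBr2, tolerates the two ortho-methoxy groups because the small ylide attacks the formyl carbon outside the ring plane, and zinc as bromine acceptor keeps the electron-rich ring free from Ph3PBr2.

Step 6
Reactants: 12 3-(2,2-dibromovinyl)-1,2,4,5-tetramethoxybenzene
Product: 14 3-(2,3,5,6-tetramethoxyphenyl)propiolic acid, via lithium (2,3,5,6-tetramethoxyphenyl)acetylide 13 (not isolated)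
Conditions: n-BuLi (2.1 equiv), THF, −78 °C; CO2 (dry gas), −78 °C to rt; aq. HCl
Reagents that add atoms: carbon dioxide, O=C=O
Why: In the second stage of the Corey–Fuchs sequence, Br–Li exchange and Fritsch–Buttenberg–Wiechell rearrangement of the bromocarbenoid give the alkyne, a second equivalent of n-BuLi holds it as acetylide 13, and low-temperature carboxylation with CO2 gives the propiolic acid after acidification.

Step 7
Reactants: 8 3,4-dimethoxy-2-(trimethylsilyl)phenyl trifluoromethanesulfonate (1.5 equiv); 14 3-(2,3,5,6-tetramethoxyphenyl)propiolic acid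
Product: 17 5,6,2',3',5',6'-hexamethoxyflavone, via 3,4-dimethoxybenzyne 15 (not isolated), via ortho-hydroxyaryl ynone 16 (not isolated)
Conditions: CsF (4 equiv), THF, 125 °C, sealed tube; aq. NH4Cl
Reagents that add atoms: none
Why: Fluoride removes the silyl group of 8 with loss of triflate to give aryne 15, the caesium carboxylate of 14 adds through oxygen to the aryne carbon far from the methoxy groups (the later C8a), and the aryl anion left beside the 3-methoxy group (the later C4a) attacks the ester carbonyl through a four-membered transition state, an anionic Fries-type O-to-C acyl shift that delivers the ortho-acyl phenoxide 16 with the new C8a–O1 and C4a–C4 bonds. The closest known reaction type is the CsF-mediated formal insertion of arynes from ortho-silylaryl triflates into the C–O bond of carboxylic acids, which gives ortho-hydroxyaryl ketones and, with acrylic or arylpropiolic acids, chromanones or flavones after conjugate closure. Ring C then closes by 6-endo-dig oxa-Michael addition of the phenoxide oxygen O1 to the alkyne carbon that carries ring B (C2), followed by protonation at C3. No stereocentre is formed. Two selectivities are required: the orientation of addition to the unsymmetrical aryne, which the inductively withdrawing methoxy group next to the triple bond secures by distorting the aryne so that the nucleophile enters at the distal carbon and the charge builds up beside the methoxy group, and 6-endo over 5-exo closure, which the aprotic medium secures because only the conjugate mode leads to a carbonyl-stabilised anion. The acyl group that migrates is an unhindered alkynyl carbonyl, so the shift should outpace protonation of the aryl anion, and the rigid C≡C spacer holds the four methoxy groups of ring B away from the carboxylate and carbonyl centres.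

**Compound list**

1 | 3,4-dimethoxyphenol | COc1ccc(O)cc1OC | starting material
2 | 3,4-dimethoxyphenyl N-isopropylcarbamate | CC(C)NC(=O)Oc1ccc(OC)c(OC)c1 | intermediate
3 | 3,4-dimethoxyphenyl N-(tert-butyldimethylsilyl)-N-isopropylcarbamate | CC(C)N(C(=O)Oc1ccc(OC)c(OC)c1)[Si](C)(C)C(C)(C)C | intermediate (not isolated)
4 | 2-lithio-3,4-dimethoxyphenyl N-(tert-butyldimethylsilyl)-N-isopropylcarbamate (lithium on the carbon between the carbamate oxygen and the 3-methoxy group) | CC(C)N(C(=O)Oc1ccc(OC)c(OC)c1[Li])[Si](C)(C)C(C)(C)C | intermediate (not isolated)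
5 | 3,4-dimethoxy-2-(trimethylsilyl)phenyl N-(tert-butyldimethylsilyl)-N-isopropylcarbamate | CC(C)N(C(=O)Oc1ccc(OC)c(OC)c1[Si](C)(C)C)[Si](C)(C)C(C)(C)C | intermediate (not isolated)
6 | 3,4-dimethoxy-2-(trimethylsilyl)phenyl N-isopropylcarbamate | CC(C)NC(=O)Oc1ccc(OC)c(OC)c1[Si](C)(C)C | intermediate
7 | 3,4-dimethoxy-2-(trimethylsilyl)phenol (present as its DBU salt) | COc1ccc(O)c([Si](C)(C)C)c1OC | intermediate (not isolated)
8 | 3,4-dimethoxy-2-(trimethylsilyl)phenyl trifluoromethanesulfonate | COc1ccc(OS(=O)(=O)C(F)(F)F)c([Si](C)(C)C)c1OC | intermediate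
9 | 1,2,4,5-tetramethoxybenzene | COc1cc(OC)c(OC)cc1OC | starting material
10 | (2,3,5,6-tetramethoxyphenyl)lithium | COc1cc(OC)c(OC)c([Li])c1OC | intermediate (not isolated)
11 | 2,3,5,6-tetramethoxybenzaldehyde | COc1cc(OC)c(OC)c(C=O)c1OC | intermediate
12 | 3-(2,2-dibromovinyl)-1,2,4,5-tetramethoxybenzene | COc1cc(OC)c(OC)c(C=C(Br)Br)c1OC | intermediate
13 | lithium (2,3,5,6-tetramethoxyphenyl)acetylide | COc1cc(OC)c(OC)c(C#C[Li])c1OC | intermediate (not isolated)
14 | 3-(2,3,5,6-tetramethoxyphenyl)propiolic acid | COc1cc(OC)c(OC)c(C#CC(=O)O)c1OC | intermediate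
15 | 3,4-dimethoxybenzyne (1,2-didehydro-3,4-dimethoxybenzene, formal triple bond between C1 and C2) | COC1=C(OC)C#CC=C1 | intermediate (not isolated)
16 | 1-(6-hydroxy-2,3-dimethoxyphenyl)-3-(2,3,5,6-tetramethoxyphenyl)prop-2-yn-1-one (present as its caesium phenoxide) | COc1ccc(O)c(C(=O)C#Cc2c(OC)c(OC)cc(OC)c2OC)c1OC | intermediate (not isolated)
17 | 5,6,2',3',5',6'-hexamethoxyflavone, 5,6-dimethoxy-2-(2,3,5,6-tetramethoxyphenyl)-4H-chromen-4-one | COc1cc(OC)c(OC)c(-c2cc(=O)c3c(OC)c(OC)ccc3o2)c1OC | target

**Summary**

Total step count: 7.
Longest linear sequence: 4 steps (steps 1, 2, 3, 7 from 1, or steps 4, 5, 6, 7 from 9).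

**Steps most likely to fail**

Step 7. The aryl anion may be protonated before the acyl shift, so that only O-arylation to the aryl ester takes place. The caesium propiolate may also lose CO2 at 125 °C, or the phenoxide may close in the 5-exo mode. The fallback is the classical stepwise ynone route; it sets out from 1 and from acetylide 13 (made from 12 as in step 6) and comes back at 16.
- Phenol 1 is protected with MOMCl and i-Pr2NEt to give 4-(methoxymethoxy)-1,2-dimethoxybenzene F1.
- n-BuLi in THF lithiates F1 at the carbon between the acetal oxygen and the methoxy group, and DMF gives 2,3-dimethoxy-6-(methoxymethoxy)benzaldehyde F2.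
- Acetylide 13 adds to F2 at −78 °C to give racemic 1-[2,3-dimethoxy-6-(methoxymethoxy)phenyl]-3-(2,3,5,6-tetramethoxyphenyl)prop-2-yn-1-ol F3.
- MnO2 in CH2Cl2 oxidises F3 to 1-[2,3-dimethoxy-6-(methoxymethoxy)phenyl]-3-(2,3,5,6-tetramethoxyphenyl)prop-2-yn-1-one F4.
- Aqueous HCl in THF removes the acetal to give 16, which is closed to 17 with Et2NH in EtOH; closure through the β-amino enone can only give the six-membered ring.

Step 2. N-silylation may be incomplete, after which the deprotonated carbamate fragments to phenoxide and isocyanate; trapping of the crowded C2 aryllithium by the silyl chloride may also be slow. The fallback uses a tertiary carbamate that needs no N-mask and is cleaved reductively; it sets out from 1 and comes back at 7.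
- Phenol 1 is acylated with ClC(O)NEt2 and K2CO3 in MeCN to give 3,4-dimethoxyphenyl N,N-diethylcarbamate F5.
- s-BuLi/TMEDA in THF at −78 °C followed by Me3SiCl gives 3,4-dimethoxy-2-(trimethylsilyl)phenyl N,N-diethylcarbamate F6.
- LiAlH4 in THF cleaves the carbamate to phenol 7, which is triflated with PhNTf2 and DBU as in the second half of step 3 to reach 8.

Step 6. Surplus n-BuLi may metalate the last ring C–H, which lies between two methoxy groups, and lead to double carboxylation; rearrangement of the bromocarbenoid may also be incomplete. The fallback builds the alkyne by diazophosphonate homologation; it sets out from 11 and comes back at 13.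
- Aldehyde 11 is treated with dimethyl (1-diazo-2-oxopropyl)phosphonate and K2CO3 in MeOH (Ohira–Bestmann form of the Seyferth–Gilbert homologation) to give 3-ethynyl-1,2,4,5-tetramethoxybenzene F7.
- One equivalent of LiN(SiMe3)2 in THF at −78 °C, too weak a base to metalate the ring, converts F7 into acetylide 13, which is carboxylated with CO2 to 14 as in step 6.

Further compounds
F1 | step 7 | 4-(methoxymethoxy)-1,2-dimethoxybenzene | COCOc1ccc(OC)c(OC)c1
F2 | step 7 | 2,3-dimethoxy-6-(methoxymethoxy)benzaldehyde | COCOc1ccc(OC)c(OC)c1C=O
F3 | step 7 | 1-[2,3-dimethoxy-6-(methoxymethoxy)phenyl]-3-(2,3,5,6-tetramethoxyphenyl)prop-2-yn-1-ol (racemic) | COCOc1ccc(OC)c(OC)c1C(O)C#Cc1c(OC)c(OC)cc(OC)c1OC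
F4 | step 7 | 1-[2,3-dimethoxy-6-(methoxymethoxy)phenyl]-3-(2,3,5,6-tetramethoxyphenyl)prop-2-yn-1-one | COCOc1ccc(OC)c(OC)c1C(=O)C#Cc1c(OC)c(OC)cc(OC)c1OC
F5 | step 2 | 3,4-dimethoxyphenyl N,N-diethylcarbamate | CCN(CC)C(=O)Oc1ccc(OC)c(OC)c1
F6 | step 2 | 3,4-dimethoxy-2-(trimethylsilyl)phenyl N,N-diethylcarbamate | CCN(CC)C(=O)Oc1ccc(OC)c(OC)c1[Si](C)(C)C
F7 | step 6 | 3-ethynyl-1,2,4,5-tetramethoxybenzene | COc1cc(OC)c(OC)c(C#C)c1OC
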